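The readings are simulated for substances that don't exist.

The mono adduct is the thing to watch. Reagent makes it from substrate, and reagent then consumes it too.

| flask | substrate | reagent | remark | time |
|---|---|---|---|---|
| north-east | 0.050 M | 0.048 M | run made earlier |  |
| south | 0.050 M | 0.28 M | run made earlier |  |
| eta | 0.050 M | 0.0400 M |  | 80 min |
| delta | 0.050 M | 0.0600 M |  | 80 min |
| epsilon | 0.050 M | 0.200 M |  | 80 min |

| run | time / min | mono adduct / % | substrate / % |
|---|---|---|---|
| north-east | 5.00 | 40 | 48 |
| north-east | 6.00 | 43 | 44 |
| north-east | 10.0 | 49 | 32 |
| north-east | 15.0 | 53 | 25 |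
| north-east | 25.0 | 58 | 20 |
| north-east | 40.0 | 58 | 13 |
| north-east | 60.0 | 58 | 11 |
| south | 8.00 | 53 | 0 |
| south | 15.0 | 36 | 0 |
| south | 25.0 | 24 | 4 |
| south | 30.0 | 20 | 2 |
| south | 40.0 | 12 | 1 |
| south | 50.0 | 8 | 0 |
| south | 60.0 | 4 | 1 |

(standard deviation of a reading: 1.5 percentage points)

- which of these holds the largest part of the substrate at the end of eta (substrate / bis adduct / other mono adduct / mono adduct)
- which of these holds the largest part of the substrate at the end of delta (substrate / bis adduct / other mono adduct / mono adduct)
- which of these holds the largest part of the substrate at the end of epsilon (substrate / bis adduct / other mono adduct / mono adduct)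
- final mono adduct in epsilon, as a percentage of the substrate charged



First instants. I read the substrate step from the north-east run, where charges are nearly equal and half of the substrate has reacted by 5.00 min:

4.33 L mol⁻¹ min⁻¹

In epsilon that gives substrate a time constant of 1.15 min, far shorter than the run of 80 min.

Middle. The south run reads 0 % substrate at 8.00 min, so from there I read the decay of its mono adduct, at this pseudo-first-order rate:

0.0464 min⁻¹

Running that back to zero time gives a reading of 76.8 % as the mono adduct's share of substrate.  Dividing by the surplus, c_reagent − c_substrate, gives the loss constant: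

0.202 L mol⁻¹ min⁻¹

The loss constant is mono adduct's decay rate per mole per litre of surplus reagent.

End. The crossing is where the lifetime, the inverse of loss constant times surplus, equals the run time, so compare it with 80 min.

- Epsilon: 33.0 min, shorter than the run. I expect 6.82 % mono adduct, with bis adduct ahead.
- Delta: 495 min, longer than the run, so I expect mono adduct to stay ahead.
- Eta: reagent is the limiting reagent, 0.0400 M against 0.050 M, so there is no surplus. The last north-east reading has mono adduct ahead of substrate, and I expect the same in eta.

The forecast named mono adduct for eta, mono adduct for delta and bis adduct for epsilon, with 8 % mono adduct (5 % to 12 %), a little above mine, on “about 77% of substrate going to mono adduct”.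

Among the four choices asked, the flasks give mono adduct for eta, mono adduct for delta and bis adduct for epsilon, with 9.38 % mono adduct in epsilon.

    substrate + reagent → mono adduct + by-product (k = 4.50 L mol⁻¹ min⁻¹)
    substrate + reagent → other mono adduct + by-product (k = 1.50 L mol⁻¹ min⁻¹)
    reagent + mono adduct → bis adduct + by-product (k = 0.0540 L mol⁻¹ min⁻¹)
    reagent + other mono adduct → bis adduct + by-product (k = 0.390 L mol⁻¹ min⁻¹)
    reagent → decomposition product (k = 6.40 × 10⁻⁵ min⁻¹)
    reagent ⇌ dormant form (K = 0.280, k = 0.220 min⁻¹)
    reagent + mono adduct → over-reaction product (k = 0.230 L mol⁻¹ min⁻¹)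

In epsilon at 0.665 min, mono adduct goes to over-reaction product 4.3 times as fast as to bis adduct. By 80.0 min epsilon holds 53.1 % over-reaction product beside 36.0 % bis adduct. Epsilon's reagent then stands at 0.0819 M free plus 0.0230 M dormant form, so the loss constant gives a lifetime of 47.2 min. Carried on from 9.38 % to a reading of the same flask at 2.5 h, that lifetime predicts 2.13 % mono adduct, and that reading holds 1.93 %.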